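**Retrosynthetic overview**
1. Cespitularin K comes from acetylation of the C6 alcohol 17, a 4,4-dimethyl-tetrahydroindene-1,3-dione whose C1 and C9 are spanned by a seven-carbon ansa bridge.
2. Key step (one flask): vinyl hydroboration, methoxide-triggered ylidenebutenolide → cyclopent-4-ene-1,3-dione acyl shift, and B-alkyl Suzuki closure of C3–C4. The dione ring and the twelve-membered ring are made together, and C9 is fixed by the bridge.
3. The ylidenebutenolide (a masked dione carrying C6–C10) comes from a tandem Sonogashira/lactonisation of a ring A β-bromo acid with commercial (E)-3-methylpent-2-en-4-yn-1-ol. C4/C5/C20 are added by 2-bromoallylation, and C6 is set by CBS reduction.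
4. Ring A and C1: copper-catalysed asymmetric vinyl conjugate addition/methylation of 2-methylcyclohex-2-enone, then Vilsmeier bromoformylation and Pinnick oxidation.
5. Ring order: ring A (bought as the enone) → butenolide (temporary) → cyclopentenedione → twelve-membered ring.

Numbering used below: C1 (ring A CH carrying the bridge), C2, C3, C4 (=C20H2), C5, C6 (OAc), C7=C8 (C19 methyl), C9 (CH between the ketones), C10 and C18 (ketones), C11=C12 (ring-fusion alkene), C13, C14, C15 (gem-dimethyl).
Assumption: the doubly activated C9 centre is under thermodynamic control, and the required 9S epimer (C8 on the same face as the C1–C2 bond, as the SMILES encodes) is the only one the bridge can span without severe strain.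

**Step 1**
Reactants: 1 2-methylcyclohex-2-en-1-one; 2 vinylmagnesium bromide
Product: 4 (3S)-3-ethenyl-2,2-dimethylcyclohexan-1-one, via magnesium enolate 3 (not isolated)
Conditions: 2 (1.4 equiv), Cu(OTf)2 (4 mol %), chiral hydroxyalkyl-imidazolinium chloride (NHC precursor, 5 mol %; enantiomer that directs attack to the Re face of C3), Et2O, −30 °C; then MeI, DMPU, −30 °C → rt
Reagents that add atoms: iodomethane CI
Why: Copper-catalysed asymmetric conjugate addition with enolate alkylation (established for alkyl Grignard reagents on this enone; vinyl transfer is the less proven variant): the catalyst formed from Cu(OTf)2 and the chiral NHC delivers vinyl to the Re face of C3, which sets skeleton C1, and the regiodefined enolate 3 is C-methylated to give the gem-dimethyl carbon.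

**Step 2**
Reactants: 4 (3S)-3-ethenyl-2,2-dimethylcyclohexan-1-one
Product: 5 (4S)-2-bromo-4-ethenyl-3,3-dimethylcyclohex-1-ene-1-carbaldehyde
Conditions: PBr3, DMF, CHCl3, 0 → 60 °C; aq. NaOAc
Reagents that add atoms: N,N-dimethylformamide CN(C)C=O; phosphorus tribromide BrP(Br)Br; water O
Why: Vilsmeier–Haack–Arnold bromoformylation: the ketone can enolise only toward its CH2 side, so formylation occurs there and the carbonyl oxygen is exchanged for bromide, giving the tetrasubstituted β-bromo enal (C11–Br, C12–CHO) without touching the stereocentre.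

**Step 3**
Reactants: 5 (4S)-2-bromo-4-ethenyl-3,3-dimethylcyclohex-1-ene-1-carbaldehyde
Product: 6 (4S)-2-bromo-4-ethenyl-3,3-dimethylcyclohex-1-ene-1-carboxylic acid
Conditions: NaClO2, NaH2PO4, 2-methyl-2-butene, t-BuOH/H2O, 0 °C → rt
Reagents that add atoms: sodium chlorite [Na+].[O-]Cl=O
Why: Pinnick oxidation converts the enal to the acid while the scavenger protects the vinyl group and the vinyl bromide is inert.

**Step 4**
Reactants: 6 (4S)-2-bromo-4-ethenyl-3,3-dimethylcyclohex-1-ene-1-carboxylic acid; 7 (2E)-3-methylpent-2-en-4-yn-1-ol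
Product: 9 (3Z,5S)-5-ethenyl-3-[(2E)-4-hydroxy-2-methylbut-2-en-1-ylidene]-4,4-dimethyl-4,5,6,7-tetrahydro-2-benzofuran-1(3H)-one, via enyne acid 8 (not isolated)
Conditions: PdCl2(PPh3)2 (5 mol %), CuI (10 mol %), Et3N, MeCN, 50 °C
Reagents that add atoms: none
Why: Tandem Sonogashira coupling/5-exo-dig lactonisation: the activated β-bromo acid couples with the slim terminal alkyne and the cis carboxylate adds anti across the activated triple bond, giving the (Z)-γ-ylidenebutenolide (a masked 2-alkenyl-cyclopentenedione) with the E olefin of 7 carried through unchanged.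

**Step 5**
Reactants: 9 (3Z,5S)-5-ethenyl-3-[(2E)-4-hydroxy-2-methylbut-2-en-1-ylidene]-4,4-dimethyl-4,5,6,7-tetrahydro-2-benzofuran-1(3H)-one
Product: 10 (2E,4Z)-4-[(5S)-5-ethenyl-4,4-dimethyl-1-oxo-4,5,6,7-tetrahydro-2-benzofuran-3(1H)-ylidene]-3-methylbut-2-enal
Conditions: MnO2 (activated), CH2Cl2, rt
Reagents that add atoms: none
Why: MnO2 oxidises the primary dienylic alcohol selectively to the aldehyde under neutral conditions that the enol lactone tolerates.

**Step 6**
Reactants: 10 (2E,4Z)-4-[(5S)-5-ethenyl-4,4-dimethyl-1-oxo-4,5,6,7-tetrahydro-2-benzofuran-3(1H)-ylidene]-3-methylbut-2-enal; 11 2,3-dibromoprop-1-ene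
Product: 12 (3Z,5S)-3-[(2E)-6-bromo-4-hydroxy-2-methylhepta-2,6-dien-1-ylidene]-5-ethenyl-4,4-dimethyl-4,5,6,7-tetrahydro-2-benzofuran-1(3H)-one (both carbinol epimers)
Conditions: In powder, THF/H2O 1:1, rt
Reagents that add atoms: none
Why: Indium-mediated Barbier 2-bromoallylation is chemoselective for the aldehyde and installs C4, C5, C20 and the vinyl bromide needed for ring closure; the carbinol forms unselectively and is corrected in steps 7 and 8.

**Step 7**
Reactants: 12 (3Z,5S)-3-[(2E)-6-bromo-4-hydroxy-2-methylhepta-2,6-dien-1-ylidene]-5-ethenyl-4,4-dimethyl-4,5,6,7-tetrahydro-2-benzofuran-1(3H)-one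
Product: 13 (3Z,5S)-3-[(2E)-6-bromo-2-methyl-4-oxohepta-2,6-dien-1-ylidene]-5-ethenyl-4,4-dimethyl-4,5,6,7-tetrahydro-2-benzofuran-1(3H)-one
Conditions: Dess–Martin periodinane, pyridine, CH2Cl2, 0 °C
Reagents that add atoms: none
Why: Dess–Martin oxidation under buffered conditions converts the acid-sensitive dienylic alcohol to the dienone without isomerising the skipped vinyl bromide.

**Step 8**
Reactants: 13 (3Z,5S)-3-[(2E)-6-bromo-2-methyl-4-oxohepta-2,6-dien-1-ylidene]-5-ethenyl-4,4-dimethyl-4,5,6,7-tetrahydro-2-benzofuran-1(3H)-one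
Product: 14 (3Z,5S)-3-[(2E,4S)-6-bromo-4-hydroxy-2-methylhepta-2,6-dien-1-ylidene]-5-ethenyl-4,4-dimethyl-4,5,6,7-tetrahydro-2-benzofuran-1(3H)-one
Conditions: (R)-2-methyl-CBS-oxazaborolidine (30 mol %), catecholborane, toluene, −78 → −40 °C; MeOH, aq. NaHCO3
Reagents that add atoms: none
Why: Corey–Bakshi–Shibata reduction: the dienyl arm acts as the large group, so the (R)-catalyst gives the (S)-carbinol (skeleton C6) under reagent control, independent of the remote C1 centre, and catecholborane at low temperature does not hydroborate the alkenes.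

**Step 9**
Reactants: 14 (3Z,5S)-3-[(2E,4S)-6-bromo-4-hydroxy-2-methylhepta-2,6-dien-1-ylidene]-5-ethenyl-4,4-dimethyl-4,5,6,7-tetrahydro-2-benzofuran-1(3H)-one
Product: 17 6-O-deacetylcespitularin K (1R,6S,9S,7E), via alkylborane 15 (not isolated), via enolate borate disodium salt 16 (not isolated)
Conditions: 9-BBN (3 equiv), THF, 0 °C → rt; NaOMe (6 equiv), MeOH, rt, 1 h; then syringe-pump addition into Pd(dppf)Cl2 (20 mol %), AsPh3 (40 mol %), THF/DMF, 60 °C (final 2 mM); aq. NH4Cl
Reagents that add atoms: none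
Why: Proposed new method: 9-BBN adds only to the monosubstituted vinyl group; methoxide then opens the enol lactone to a keto-ester enolate whose C9 recloses on the ester (5-exo-trig Claisen, the classical alkylidenephthalide → indane-1,3-dione rearrangement) and also converts the borane into the borate needed for transmetalation; oxidative addition of the vinyl bromide to zerovalent palladium, transmetalation and reductive elimination then close the twelve-membered ring at C3–C4 (closest known reactions: ylidenebutenolide → cyclopent-4-ene-1,3-dione rearrangement and macrocyclic B-alkyl Suzuki–Miyaura coupling), and C9 is set on protonation because the bridge anchored at C1 covers one face so the proton enters from the other.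

**Step 10**
Reactants: 17 6-O-deacetylcespitularin K
Product: 18 cespitularin K
Conditions: Ac2O, pyridine, DMAP (cat.), CH2Cl2, 0 °C
Reagents that add atoms: acetic anhydride CC(=O)OC(C)=O
Why: Standard acylation of the secondary allylic alcohol; the dione cannot form an enol acetate (it would be a cyclopentadienone), and the C7=C8 π-bond lies roughly orthogonal to the C9–H bond, so acetate loss or olefin migration through the enolate is not expected.

**Compound list**
1 | 2-methylcyclohex-2-en-1-one | CC1=CCCCC1=O | starting material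
2 | vinylmagnesium bromide | C=C[Mg]Br | starting material
3 | bromomagnesium (3S)-3-ethenyl-2-methylcyclohex-1-en-1-olate | C=C[C@@H]1CCCC(O[Mg]Br)=C1C | intermediate
4 | (3S)-3-ethenyl-2,2-dimethylcyclohexan-1-one | C=C[C@@H]1CCCC(=O)C1(C)C | intermediate
5 | (4S)-2-bromo-4-ethenyl-3,3-dimethylcyclohex-1-ene-1-carbaldehyde | C=C[C@@H]1CCC(C=O)=C(Br)C1(C)C | intermediate
6 | (4S)-2-bromo-4-ethenyl-3,3-dimethylcyclohex-1-ene-1-carboxylic acid | C=C[C@@H]1CCC(C(=O)O)=C(Br)C1(C)C | intermediate
7 | (2E)-3-methylpent-2-en-4-yn-1-ol | C#C/C(C)=C/CO | starting material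
8 | (4S)-4-ethenyl-2-[(3E)-5-hydroxy-3-methylpent-3-en-1-yn-1-yl]-3,3-dimethylcyclohex-1-ene-1-carboxylic acid | C=C[C@@H]1CCC(C(=O)O)=C(C#C/C(C)=C/CO)C1(C)C | intermediate
9 | (3Z,5S)-5-ethenyl-3-[(2E)-4-hydroxy-2-methylbut-2-en-1-ylidene]-4,4-dimethyl-4,5,6,7-tetrahydro-2-benzofuran-1(3H)-one | C=C[C@@H]1CCC2=C(/C(=C/C(C)=C/CO)OC2=O)C1(C)C | intermediate
10 | (2E,4Z)-4-[(5S)-5-ethenyl-4,4-dimethyl-1-oxo-4,5,6,7-tetrahydro-2-benzofuran-3(1H)-ylidene]-3-methylbut-2-enal | C=C[C@@H]1CCC2=C(/C(=C/C(C)=C/C=O)OC2=O)C1(C)C | intermediate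
11 | 2,3-dibromoprop-1-ene | C=C(Br)CBr | starting material
12 | (3Z,5S)-3-[(2E)-6-bromo-4-hydroxy-2-methylhepta-2,6-dien-1-ylidene]-5-ethenyl-4,4-dimethyl-4,5,6,7-tetrahydro-2-benzofuran-1(3H)-one, mixture of carbinol epimers | C=C[C@@H]1CCC2=C(/C(=C/C(C)=C/C(O)CC(Br)=C)OC2=O)C1(C)C | intermediate
13 | (3Z,5S)-3-[(2E)-6-bromo-2-methyl-4-oxohepta-2,6-dien-1-ylidene]-5-ethenyl-4,4-dimethyl-4,5,6,7-tetrahydro-2-benzofuran-1(3H)-one | C=C[C@@H]1CCC2=C(/C(=C/C(C)=C/C(=O)CC(Br)=C)OC2=O)C1(C)C | intermediate
14 | (3Z,5S)-3-[(2E,4S)-6-bromo-4-hydroxy-2-methylhepta-2,6-dien-1-ylidene]-5-ethenyl-4,4-dimethyl-4,5,6,7-tetrahydro-2-benzofuran-1(3H)-one | C=C[C@@H]1CCC2=C(/C(=C/C(C)=C/[C@@H](O)CC(Br)=C)OC2=O)C1(C)C | intermediate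
15 | 9-{2-[(3Z,5R)-3-[(2E,4S)-6-bromo-4-hydroxy-2-methylhepta-2,6-dien-1-ylidene]-4,4-dimethyl-1-oxo-1,3,4,5,6,7-hexahydro-2-benzofuran-5-yl]ethyl}-9-borabicyclo[3.3.1]nonane | C1CCC2CCCC1B2CC[C@@H]3CCC4=C(/C(=C/C(C)=C/[C@@H](O)CC(Br)=C)OC4=O)C3(C)C | intermediate
16 | disodium (5R)-2-[(2E,4S)-6-bromo-4-hydroxyhepta-2,6-dien-2-yl]-5-[2-(9-methoxy-9-boranuidabicyclo[3.3.1]non-9-yl)ethyl]-4,4-dimethyl-3-oxo-4,5,6,7-tetrahydroinden-1-olate | CO[B-]1(CC[C@@H]2CCC3=C(C(=O)C(/C(C)=C/[C@@H](O)CC(Br)=C)=C3[O-])C2(C)C)C4CCCC1CCC4.[Na+].[Na+] | intermediate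
17 | 6-O-deacetylcespitularin K: 4,4-dimethyl-4,5,6,7-tetrahydro-2H-indene-1,3-dione whose C5 (skeleton C1, R) and C2 (skeleton C9, S) are joined by the bridge C5–CH2–CH2–C(=CH2)–CH2–CH(OH)(S)–CH=C(CH3)–C2 with a 7E olefin | C=C1CC[C@@H]2CCC3=C(C(=O)[C@H](C3=O)/C(C)=C/[C@@H](O)C1)C2(C)C | intermediate
18 | cespitularin K (the 6-O-acetate of 17; 1R,6S,9S,7E) | C=C1CC[C@@H]2CCC3=C(C(=O)[C@H](C3=O)/C(C)=C/[C@@H](OC(C)=O)C1)C2(C)C | target

**Totals**
Total step count: 10. Longest linear sequence: 10 steps (1 → 18).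

**Three steps most likely to fail**

Step 9 (one-flask acyl shift/ansa Suzuki closure). Risks are interference of the dione enolate or methoxide with the palladium cycle, and hydrodebromination. The fallback sets out from 14 and returns at 17, separating the two events and inverting their order. After the same hydroboration to 15, the ring is closed first on the neutral enol lactone with a methoxide-free base (Pd(dppf)Cl2, AsPh3, K3PO4, DMF/THF/H2O, 50 °C, high dilution). This gives the macrocyclic ylidenebutenolide (5R,6S,7E,9Z)-6-hydroxy-12-membered carbocycle fused to the butenolide F4. NaOMe in MeOH at rt then performs the acyl shift inside the macrocycle, so the cyclopentenedione becomes the last ring formed, and acidic work-up gives 17.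

Step 1 (asymmetric vinyl transfer to an α-methyl enone). Vinyl Grignard reagents may give low ee under conditions optimised for alkyl reagents. The fallback sets out from 1 and returns at 4, using the well-precedented alkyl addition and then excising one carbon. Compound 1, but-3-enylmagnesium bromide, the same Cu(OTf)2/NHC catalyst and MeI trapping give (3S)-3-(but-3-en-1-yl)-2,2-dimethylcyclohexan-1-one F1. Ozonolysis (O3, CH2Cl2, −78 °C; PPh3) gives 3-[(1S)-2,2-dimethyl-3-oxocyclohexyl]propanal F2. Rhodium-catalysed transfer dehydroformylation ([Rh(cod)OMe]2, Xantphos, 3-methoxybenzoic acid, norbornadiene, THF, 90 °C) then removes the formyl group and a β-hydrogen to give 4.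

Step 4 (tandem coupling at the hindered C–Br; 6-endo closure to a pyranone is the competing path). The fallback sets out from 5 and returns at 9, decoupling C–C bond formation from lactonisation. Sonogashira coupling of the carboxylate-free β-bromo enal 5 with 7 (PdCl2(PPh3)2, CuI, Et3N, THF, rt) gives (4S)-4-ethenyl-2-[(3E)-5-hydroxy-3-methylpent-3-en-1-yn-1-yl]-3,3-dimethylcyclohex-1-ene-1-carbaldehyde F3. Pinnick oxidation gives acid 8, now isolated. AgNO3 (10 mol %) in acetone then effects a 5-exo-dig cycloisomerisation, which favours the five-membered ylidenebutenolide, to give 9.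

**Further compounds**
F1 | step 1 | (3S)-3-(but-3-en-1-yl)-2,2-dimethylcyclohexan-1-one | C=CCC[C@@H]1CCCC(=O)C1(C)C
F2 | step 1 | 3-[(1S)-2,2-dimethyl-3-oxocyclohexyl]propanal | O=CCC[C@@H]1CCCC(=O)C1(C)C
F3 | step 4 | (4S)-4-ethenyl-2-[(3E)-5-hydroxy-3-methylpent-3-en-1-yn-1-yl]-3,3-dimethylcyclohex-1-ene-1-carbaldehyde | C=C[C@@H]1CCC(C=O)=C(C#C/C(C)=C/CO)C1(C)C
F4 | step 9 | macrocyclic ylidenebutenolide: 4,4-dimethyl-4,5,6,7-tetrahydro-2-benzofuran-1(3H)-one whose C5 (R) and C3 are joined by C5–CH2–CH2–C(=CH2)–CH2–CH(OH)(S)–CH=C(CH3)–CH=C3 (7E, 9Z) | C=C1CC[C@@H]2CCC3=C(/C(=C/C(C)=C/[C@@H](O)C1)OC3=O)C2(C)C
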